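The red run showed me first that E does not stay: its share of the J charged fell from 87.1% at 52 s to 78.3% at 110 s.

| flask | J | L | time |
|---|---|---|---|
| teal | 0.100 M | 0.200 M |  |
| grey | 0.0400 M | 0.140 M |  |
| ochre | 0.200 M | 0.200 M |  |
| red | 0.100 M | 0.600 M |  |
| green | 0.100 M | 0.200 M | 440 s |

| teal run: time / s | teal run: [E] / M | grey run: time / s | grey run: [E] / M | ochre run: time / s | ochre run: [E] / M | red run: time / s | red run: [E] / M |
|---|---|---|---|---|---|---|---|
| 3.9 | 0.0062 | 3.9 | 0.0016 | 3.9 | 0.0120 | 3.9 | 0.0396 |
| 12 | 0.0154 | 12 | 0.0036 | 12 | 0.0278 | 12 | 0.0711 |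
| 23 | 0.0253 | 23 | 0.0058 | 23 | 0.0445 | 23 | 0.0839 |
| 36 | 0.0322 | 36 | 0.0089 | 36 | 0.0558 | 36 | 0.0880 |
| 52 | 0.0375 | 52 | 0.0105 | 52 | 0.0643 | 52 | 0.0871 |
| 69 | 0.0426 | 69 | 0.0115 | 69 | 0.0694 | 69 | 0.0857 |
| 89 | 0.0438 | 89 | 0.0126 | 89 | 0.0734 | 89 | 0.0819 |
| 110 | 0.0457 | 110 | 0.0137 | 110 | 0.0743 | 110 | 0.0783 |

(each reading ± 5 × 10⁻⁴ M)

- the exponent of [L] in the starting rate at the charge of the teal run (at the point where two percent of the J have become E)
- the exponent of [J] in the starting rate at the charge of the teal run (at the point where two percent of the J have become E) (one fixed amount of E, the same in the runs compared)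
- E in the green run at 440 s, as a share of the J charged

- Overall: J + L -> E.
- Constant volume, constant temperature.
- An order is taken over about fifteen percent of the charge, up and down.

From that fall in the red run I read what I call the fade rate, 0.00184 s⁻¹, the fraction of the E present that goes each second. It is a net reading, taken while the red flask may still have been making E.

The first readings gave the orders. Treating the teal and red runs as first order in J, I got an exponent of [L] of 1.88. Ochre against teal, at equal L, gave an exponent of [J] of 0.953.

The green flask has the teal charge, so I followed the teal run to its last reading, 45.7% of the J at 110 s. The fade rate over the remaining 330 s keeps 54.6% of that, which leaves 24.9%.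

The weak link was that this sum lets the flask make nothing after 110 s, yet the teal run was still rising there. Its making rate is the rise plus the fade: 0.00478 s⁻¹ of the charge between 23 s and 52 s, and 0.00173 s⁻¹ over the last two readings. I assumed that the rate went on falling at that pace, by a factor e every 60.8 s, and on that assumption I reckoned a further 10.5% of the charge still to come; this tail was a rough guess at its shape, not a reading. Taken as made about 60.8 s after the last reading, that E keeps 61.0%. My rough estimate became 31.3%.

The forecast gave 1.8, 1 and 33%, a little above my sum, reading from the red run “so E also drains slowly”.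

The flask gave 2.0, 1.0 and 31.7%, and the forecast stands within its margins.

    J + 2 L → E + L (0.4180 L² mol⁻² s⁻¹)
    E → Ja (0.002310 s⁻¹)
    2 L → Gy (0.01510 L mol⁻¹ s⁻¹)

The conversion of E into Ja is the main reason the green flask ends where it does. The same green flask without that step reaches 71.3% at 440 s instead of 31.7%, a difference of 40 percentage points. Set on the 31.7% standing in the green flask at 440 s, the fade rate read on the red run takes about 5.82 × 10⁻⁴ s⁻¹ of the charge each second.

The numbers in the tables stem from a simulated flask with constants of no real substance, noise included.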